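## Retrosynthetic overview

1. Numbering: ring B = C8a–C1(aryl)–C2(C9)–C3(C10)–C4–C4a; ring A = C4a, C5 (H), C6 (OMe), C7 (OH), C8 (OH), C8a. The strategy rests on the C8 hydroxyl lying ortho to C8a, the ring A carbon that bears the diarylmethine C1: a leaving group on C1 unmasks the o-quinone methide O=C8–C8a=C1, electrophilic at C1.
2. Target 20 ⇐ benzyl ether 19 (hydrogenolysis at C7–O) ⇐ cis-fused lactone 18 (LiAlH4 opens the lactone to the C9/C10 diol).
3. Key disconnection C1–C2: 18 ⇐ sulfone 15; base releases the methide and the lactone enolate carbon C2 closes ring B on C1.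
4. 15 ⇐ carbinol 13 ⇐ salicylaldehyde 10 + aryl Grignard reagent 12; 10 ⇐ phenol lactone 9 by ortho-formylation at C8a; 9 ⇐ Stobbe half-ester 5 by asymmetric hydrogenation (C3, the only relay stereocentre) and ester reduction.
5. Ring order: ring A and the trimethoxyphenyl ring are bought; the lactone ring is made in step 5, ring B in step 9, and the lactone is opened in step 10.

Key step: step 9

Remark 1: carbinol 13 and sulfone 15 are carried as mixtures of C1 epimers, because C1 becomes trigonal in step 9 and its configuration is set anew there.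

Remark 2: the (R,R) antipode of Et-DuPhos [1,2-bis(2,5-diethylphospholan-1-yl)benzene] is assumed, by analogy with itaconate hydrogenations, to give the (S) acid 6; if the sense is the reverse, the (S,S) antipode is used with no other change.

Remark 3: the C8 phenol is masked as a MOM ether for the Stobbe condensation only, so that no phenoxide is present there; the acid of step 5 removes it.

## Route

Step 1
Reactants: 1 3,4-dihydroxy-5-methoxybenzaldehyde
Product: 2 4-(benzyloxy)-3-hydroxy-5-methoxybenzaldehyde
Conditions: BnBr (1.05 equiv), Li2CO3 (1.2 equiv), DMF, 45 °C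
Reagents that add atoms: benzyl bromide, BrCc1ccccc1
Why: Williamson etherification under weak-base control; the hydroxyl para to the formyl group (the later C7 oxygen) is the more acidic phenol, so Li2CO3 should ionise and benzylate it selectively.

Step 2
Reactants: 2 4-(benzyloxy)-3-hydroxy-5-methoxybenzaldehyde
Product: 3 4-(benzyloxy)-3-methoxy-5-(methoxymethoxy)benzaldehyde
Conditions: MOMCl, iPr2NEt, CH2Cl2, 0 °C → rt
Reagents that add atoms: chloromethyl methyl ether, COCCl
Why: Acetal (MOM) protection of the remaining phenol, stable to the alkoxide of step 3 and cleaved by the acid of step 5.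

Step 3
Reactants: 3 4-(benzyloxy)-3-methoxy-5-(methoxymethoxy)benzaldehyde; 4 dimethyl succinate
Product: 5 (E)-4-[4-(benzyloxy)-3-methoxy-5-(methoxymethoxy)phenyl]-3-(methoxycarbonyl)but-3-enoic acid
Conditions: NaOMe (2.5 equiv), MeOH, reflux; then aq. HCl
Reagents that add atoms: none
Why: Stobbe condensation; it should give the (E)-arylidene succinic half-ester with the free acid on the CH2 arm, which fixes which carbonyl becomes C9 (acid) and which becomes C10 (ester).

Step 4
Reactants: 5 (E)-4-[4-(benzyloxy)-3-methoxy-5-(methoxymethoxy)phenyl]-3-(methoxycarbonyl)but-3-enoic acid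
Product: 6 (3S)-4-[4-(benzyloxy)-3-methoxy-5-(methoxymethoxy)phenyl]-3-(methoxycarbonyl)butanoic acid
Conditions: [Rh(cod)((R,R)-Et-DuPhos)]BF4 (1 mol%), H2 (5 bar), MeOH, rt
Reagents that add atoms: none
Why: Rhodium–bisphosphine asymmetric hydrogenation of a Stobbe-derived itaconate half-ester; the carboxyl group chelates rhodium and the C2-symmetric phospholane differentiates the alkene faces, which sets C3 as (S), while benzyl and MOM ethers are inert to the homogeneous catalyst.

Step 5
Reactants: 6 (3S)-4-[4-(benzyloxy)-3-methoxy-5-(methoxymethoxy)phenyl]-3-(methoxycarbonyl)butanoic acid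
Product: 9 (4S)-4-[4-(benzyloxy)-3-hydroxy-5-methoxybenzyl]dihydrofuran-2(3H)-one, via hydroxy acid 7 (not isolated), via MOM lactone 8 (not isolated)
Conditions: KOH (1 equiv), EtOH; Ca(BH4)2 (from NaBH4, CaCl2), EtOH, −10 °C → rt; then 3 M HCl, MeOH, 50 °C
Reagents that add atoms: none
Why: Chemoselective borohydride reduction: Ca(BH4)2 reduces the methyl ester but not the potassium carboxylate, and acid then closes the γ-lactone (C9 carbonyl, C10H2–O) and cleaves the MOM acetal, which methanol traps as dimethoxymethane; C3 should hold because hydride delivery to the ester outruns its enolisation.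

Step 6
Reactants: 9 (4S)-4-[4-(benzyloxy)-3-hydroxy-5-methoxybenzyl]dihydrofuran-2(3H)-one
Product: 10 3-(benzyloxy)-2-hydroxy-4-methoxy-6-{[(3S)-5-oxotetrahydrofuran-3-yl]methyl}benzaldehyde
Conditions: MgCl2, Et3N, (CH2O)n, MeCN, reflux; then 1 M HCl
Reagents that add atoms: paraformaldehyde (as formaldehyde), C=O
Why: Magnesium-mediated ortho-formylation of a phenol; the magnesium phenoxide delivers formaldehyde only ortho to oxygen, C8a is the single free ortho carbon (C7 carries the benzyl ether), a second formaldehyde acts as hydride acceptor, and the lactone is inert.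

Step 7
Reactants: 10 3-(benzyloxy)-2-hydroxy-4-methoxy-6-{[(3S)-5-oxotetrahydrofuran-3-yl]methyl}benzaldehyde; 11 5-bromo-1,2,3-trimethoxybenzene
Product: 13 (4S)-4-{4-(benzyloxy)-3-hydroxy-2-[hydroxy(3,4,5-trimethoxyphenyl)methyl]-5-methoxybenzyl}dihydrofuran-2(3H)-one (both C1 epimers), via arylmagnesium bromide 12 (not isolated)
Conditions: 11, Mg, THF, rt → 45 °C; then 10, THF, −78 → −30 °C (2.2 equiv of 12); aq. NH4Cl
Reagents that add atoms: none
Why: Grignard 1,2-addition; the first equivalent forms the magnesium phenoxide, which chelates and activates the neighbouring formyl group so that the aldehyde should react at low temperature while the lactone is left, and the C1 epimer mixture is of no consequence.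

Step 8
Reactants: 13 (4S)-4-{4-(benzyloxy)-3-hydroxy-2-[hydroxy(3,4,5-trimethoxyphenyl)methyl]-5-methoxybenzyl}dihydrofuran-2(3H)-one; 14 sodium p-toluenesulfinate
Product: 15 (4S)-4-{4-(benzyloxy)-3-hydroxy-5-methoxy-2-[(4-methylbenzenesulfonyl)(3,4,5-trimethoxyphenyl)methyl]benzyl}dihydrofuran-2(3H)-one (both C1 epimers)
Conditions: 14 (3 equiv), HCO2H, CH2Cl2/H2O, rt
Reagents that add atoms: none
Why: SN1-type substitution, the usual preparation of 2-(α-sulfonylbenzyl)phenols; the doubly benzylic carbinol with an ortho hydroxyl ionises in acid and sulfinate captures the cation at sulfur to give the stable sulfone.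

Step 9
Reactants: 15 (4S)-4-{4-(benzyloxy)-3-hydroxy-5-methoxy-2-[(4-methylbenzenesulfonyl)(3,4,5-trimethoxyphenyl)methyl]benzyl}dihydrofuran-2(3H)-one
Product: 18 cis-fused lactone 7-(benzyloxy)-8-hydroxy-6-methoxy-9-(3,4,5-trimethoxyphenyl)-3a,4,9,9a-tetrahydronaphtho[2,3-c]furan-1(3H)-one (3aS,9S,9aR; in ring B numbering C3 S, C1 S, C2 R; aryl trans to C9), via dilithium dianion 16 (not isolated), via quinone methide enolate 17 (not isolated)
Conditions: LiN(SiMe3)2 (2.2 equiv), THF (0.02 M), −78 °C, then → 0 °C; aq. NH4Cl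
Reagents that add atoms: none
Why: The first equivalent of LiN(SiMe3)2 gives the C8 phenoxide and the second, at −78 °C, the lactone enolate at C2 (dianion 16); on warming the phenoxide expels p-toluenesulfinate from C1 to give the planar o-quinone methide O=C8–C8a=C1 (17), whose C1 is attacked by C2 with re-aromatisation of ring A. The closest known reaction type is the base-induced generation of o-quinone methides from 2-(α-sulfonylbenzyl)phenols with Michael capture by carbon nucleophiles, run here within one molecule. Ring B closes in a 6-endo-trig mode (C1=C8a lies inside the new ring), which the polarised, twistable aryl-substituted methide should allow. C2 is controlled by C3: the tether reaches C2 from the lactone face that carries C4, so C1 and C4 end cis on the lactone, and this cis fusion is also the more stable one to which C2 would equilibrate under the basic conditions. C1 loses the configuration it had in 15 and is set relative to C3 in a chair-like transition state with the trimethoxyphenyl group pseudoaxial on the convex face, anti to the enolate C2–C9 bond and out of the plane of the C8 oxygen, which places the aryl trans to C9. The step needs ring closure ahead of intermolecular capture of the methide, which is secured by forming the enolate before the methide is released (the phenol is far more acidic than the lactone, and sulfinate loss waits for warming), by dilution, and by limiting the base so that the hindered C1–H next to the sulfonyl group is not removed.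

Step 10
Reactants: 18 cis-fused lactone (3aS,9S,9aR)
Product: 19 [(1S,2R,3S)-7-(benzyloxy)-8-hydroxy-6-methoxy-1-(3,4,5-trimethoxyphenyl)-1,2,3,4-tetrahydronaphthalene-2,3-diyl]dimethanol (ring B numbering)
Conditions: LiAlH4 (3 equiv), THF, 0 °C → rt; aq. NaOH work-up
Reagents that add atoms: none
Why: Hydride reduction of a lactone to the 1,4-diol; reduction should be faster than enolisation at C2 and no bond to a stereocentre is broken, so C1, C2 and C3 are kept (the phenol is carried as its aluminate).

Step 11
Reactants: 19 [(1S,2R,3S)-7-(benzyloxy)-8-hydroxy-6-methoxy-1-(3,4,5-trimethoxyphenyl)-1,2,3,4-tetrahydronaphthalene-2,3-diyl]dimethanol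
Product: 20 [(1S,2R,3S)-7,8-dihydroxy-6-methoxy-1-(3,4,5-trimethoxyphenyl)-1,2,3,4-tetrahydronaphthalene-2,3-diyl]dimethanol (ring B numbering), the target
Conditions: H2 (1 atm), 10% Pd/C, MeOH/EtOAc, rt, work-up under argon
Reagents that add atoms: none
Why: Catalytic hydrogenolysis of the benzyl ether; aryl methyl ethers, the primary alcohols and the diarylmethine C1–H should not be cleaved, and the catechol is kept from air.

## Compound list

1 | 3,4-dihydroxy-5-methoxybenzaldehyde | COc1cc(C=O)cc(O)c1O | starting material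
2 | 4-(benzyloxy)-3-hydroxy-5-methoxybenzaldehyde | COc1cc(C=O)cc(O)c1OCc1ccccc1 | intermediate
3 | 4-(benzyloxy)-3-methoxy-5-(methoxymethoxy)benzaldehyde | COCOc1cc(C=O)cc(OC)c1OCc1ccccc1 | intermediate
4 | dimethyl succinate | COC(=O)CCC(=O)OC | starting material
5 | (E)-4-[4-(benzyloxy)-3-methoxy-5-(methoxymethoxy)phenyl]-3-(methoxycarbonyl)but-3-enoic acid | COCOc1cc(/C=C(\CC(=O)O)C(=O)OC)cc(OC)c1OCc1ccccc1 | intermediate
6 | (3S)-4-[4-(benzyloxy)-3-methoxy-5-(methoxymethoxy)phenyl]-3-(methoxycarbonyl)butanoic acid | COCOc1cc(C[C@H](C(=O)OC)CC(=O)O)cc(OC)c1OCc1ccccc1 | intermediate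
7 | (3S)-4-[4-(benzyloxy)-3-methoxy-5-(methoxymethoxy)phenyl]-3-(hydroxymethyl)butanoic acid (hydroxy acid, not isolated) | COCOc1cc(C[C@H](CO)CC(=O)O)cc(OC)c1OCc1ccccc1 | intermediate
8 | (4S)-4-[4-(benzyloxy)-3-methoxy-5-(methoxymethoxy)benzyl]dihydrofuran-2(3H)-one (MOM lactone, not isolated) | COCOc1cc(C[C@@H]2COC(=O)C2)cc(OC)c1OCc1ccccc1 | intermediate
9 | (4S)-4-[4-(benzyloxy)-3-hydroxy-5-methoxybenzyl]dihydrofuran-2(3H)-one | COc1cc(C[C@@H]2COC(=O)C2)cc(O)c1OCc1ccccc1 | intermediate
10 | 3-(benzyloxy)-2-hydroxy-4-methoxy-6-{[(3S)-5-oxotetrahydrofuran-3-yl]methyl}benzaldehyde | COc1cc(C[C@@H]2COC(=O)C2)c(C=O)c(O)c1OCc1ccccc1 | intermediate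
11 | 5-bromo-1,2,3-trimethoxybenzene | COc1cc(Br)cc(OC)c1OC | starting material
12 | (3,4,5-trimethoxyphenyl)magnesium bromide (not isolated) | COc1cc([Mg]Br)cc(OC)c1OC | intermediate
13 | (4S)-4-{4-(benzyloxy)-3-hydroxy-2-[hydroxy(3,4,5-trimethoxyphenyl)methyl]-5-methoxybenzyl}dihydrofuran-2(3H)-one, both C1 epimers | COc1cc(C[C@@H]2COC(=O)C2)c(C(O)c2cc(OC)c(OC)c(OC)c2)c(O)c1OCc1ccccc1 | intermediate
14 | sodium p-toluenesulfinate | Cc1ccc(S(=O)[O-])cc1.[Na+] | starting material
15 | (4S)-4-{4-(benzyloxy)-3-hydroxy-5-methoxy-2-[(4-methylbenzenesulfonyl)(3,4,5-trimethoxyphenyl)methyl]benzyl}dihydrofuran-2(3H)-one, both C1 epimers (key-step precursor) | COc1cc(C[C@@H]2COC(=O)C2)c(C(c2cc(OC)c(OC)c(OC)c2)S(=O)(=O)c2ccc(C)cc2)c(O)c1OCc1ccccc1 | intermediate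
16 | dilithium C8 phenoxide / C2 lactone enolate of 15 (not isolated) | [Li+].[Li+].COc1cc(C[C@@H]2COC([O-])=C2)c(C(c2cc(OC)c(OC)c(OC)c2)S(=O)(=O)c2ccc(C)cc2)c([O-])c1OCc1ccccc1 | intermediate
17 | o-quinone methide O=C8–C8a=C1 carrying the lithium lactone enolate (not isolated) | [Li+].COC1=C(OCc2ccccc2)C(=O)C(=Cc2cc(OC)c(OC)c(OC)c2)C(C[C@@H]2COC([O-])=C2)=C1 | intermediate
18 | (3aS,9S,9aR)-7-(benzyloxy)-8-hydroxy-6-methoxy-9-(3,4,5-trimethoxyphenyl)-3a,4,9,9a-tetrahydronaphtho[2,3-c]furan-1(3H)-one (cis-fused lactone, aryl trans to C9; key-step product) | COc1cc2c(c(O)c1OCc1ccccc1)[C@H](c1cc(OC)c(OC)c(OC)c1)[C@H]1C(=O)OC[C@H]1C2 | intermediate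
19 | [(1S,2R,3S)-7-(benzyloxy)-8-hydroxy-6-methoxy-1-(3,4,5-trimethoxyphenyl)-1,2,3,4-tetrahydronaphthalene-2,3-diyl]dimethanol | COc1cc2c(c(O)c1OCc1ccccc1)[C@H](c1cc(OC)c(OC)c(OC)c1)[C@@H](CO)[C@@H](CO)C2 | intermediate
20 | [(1S,2R,3S)-7,8-dihydroxy-6-methoxy-1-(3,4,5-trimethoxyphenyl)-1,2,3,4-tetrahydronaphthalene-2,3-diyl]dimethanol | COc1cc2c(c(O)c1O)[C@H](c1cc(OC)c(OC)c(OC)c1)[C@@H](CO)[C@@H](CO)C2 | target

## Step count and risks

Total: 11 steps. Longest linear sequence: 11 steps (1 → 20); 4, 11 and 14 are bought and enter in steps 3, 7 and 8.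

Steps most likely to fail:

1. Step 9 (key step). The methide may not be released cleanly: the base can remove the C1 proton next to the sulfonyl group in place of the lactone α-proton, the methide can be captured between molecules before the enolate reaches it, and the face selection at C1 may be incomplete.
Fallback (sets out from aldehyde 10, returns at lactone 18; it replaces steps 7 to 9): the methide is released by carbonate transfer instead of sulfinate loss, so no acidic C1–H is present. Boc2O, iPr2NEt and cat. DMAP in CH2Cl2 convert the phenol of 10 into the aryl carbonate 2-(benzyloxy)-6-formyl-3-methoxy-5-{[(3S)-5-oxotetrahydrofuran-3-yl]methyl}phenyl tert-butyl carbonate F1. Grignard reagent 12 (1.05 equiv, THF, −78 °C) adds to the formyl group, and the magnesium alkoxide takes the Boc group over from the phenol oxygen, which forms the phenoxide of the benzylic carbonate tert-butyl {[3-(benzyloxy)-2-hydroxy-4-methoxy-6-{[(3S)-5-oxotetrahydrofuran-3-yl]methyl}phenyl](3,4,5-trimethoxyphenyl)methyl} carbonate F2 (not isolated). LiN(SiMe3)2 (1.1 equiv) is added at −78 °C to enolise the lactone, and on warming to 0 °C the phenoxide expels tert-butyl carbonate, which should give the same methide enolate 17 and then 18. The magnesium counter-ion also offers a tighter, chelated transition state for the face selection at C1.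

2. Step 7. Over-addition: the excess of aryl Grignard reagent that the free phenol demands may attack the lactone carbonyl in competition with the aldehyde.
Fallback (sets out from phenol lactone 9, returns at carbinol 13; aldehyde 10 is by-passed): the C8a–C1 bond is made by ortho-specific hydroxyalkylation of a magnesium phenoxide. EtMgBr (1.0 equiv, Et2O/toluene, 0 °C) is consumed at once by the phenol O–H of 9, and 3,4,5-trimethoxybenzaldehyde is then added in toluene at rt. The aldehyde, bound to the phenoxide magnesium, should be delivered to C8a, the only free ortho carbon, so that no carbon nucleophile able to attack the lactone is present. This fallback makes no new compound (F0).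

3. Step 4. Incomplete face discrimination in the hydrogenation would lower the enantiomeric purity of C3, the only centre that relays configuration to C1 and C2.
Fallback (sets out from aldehyde 3, returns at phenol lactone 9): C3 is set by an Evans oxazolidinone alkylation in place of catalysis. NaBH4 in MeOH reduces 3 to [4-(benzyloxy)-3-methoxy-5-(methoxymethoxy)phenyl]methanol F3, and CBr4/PPh3 in CH2Cl2 at 0 °C converts it into 2-(benzyloxy)-5-(bromomethyl)-1-methoxy-3-(methoxymethoxy)benzene F4. The succinyl imide tert-butyl 4-[(4S)-4-benzyl-2-oxooxazolidin-3-yl]-4-oxobutanoate F5 (from mono-tert-butyl succinate and (S)-4-benzyl-2-oxazolidinone with pivaloyl chloride, Et3N and LiCl) is enolised with NaN(SiMe3)2 at −78 °C and alkylated with F4. The chelated Z-enolate should be attacked on the face away from the auxiliary benzyl group, which gives tert-butyl (3S)-3-{[(4S)-4-benzyl-2-oxooxazolidin-3-yl]carbonyl}-4-[4-(benzyloxy)-3-methoxy-5-(methoxymethoxy)phenyl]butanoate F6. LiBH4 in THF with one equivalent of water reduces the imide carbonyl only and releases the auxiliary, which leaves tert-butyl (3S)-4-[4-(benzyloxy)-3-methoxy-5-(methoxymethoxy)phenyl]-3-(hydroxymethyl)butanoate F7. 3 M HCl in MeOH at 50 °C then lactonises F7 with loss of tert-butanol and cleaves the MOM ether, which gives 9.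

## Further compounds

F1 | step 9 | 2-(benzyloxy)-6-formyl-3-methoxy-5-{[(3S)-5-oxotetrahydrofuran-3-yl]methyl}phenyl tert-butyl carbonate | COc1cc(C[C@@H]2COC(=O)C2)c(C=O)c(OC(=O)OC(C)(C)C)c1OCc1ccccc1
F2 | step 9 | tert-butyl {[3-(benzyloxy)-2-hydroxy-4-methoxy-6-{[(3S)-5-oxotetrahydrofuran-3-yl]methyl}phenyl](3,4,5-trimethoxyphenyl)methyl} carbonate (magnesium phenoxide in the flask, both C1 epimers, not isolated) | COc1cc(C[C@@H]2COC(=O)C2)c(C(OC(=O)OC(C)(C)C)c2cc(OC)c(OC)c(OC)c2)c(O)c1OCc1ccccc1
F0 | step 7 | none | none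
F3 | step 4 | [4-(benzyloxy)-3-methoxy-5-(methoxymethoxy)phenyl]methanol | COCOc1cc(CO)cc(OC)c1OCc1ccccc1
F4 | step 4 | 2-(benzyloxy)-5-(bromomethyl)-1-methoxy-3-(methoxymethoxy)benzene | COCOc1cc(CBr)cc(OC)c1OCc1ccccc1
F5 | step 4 | tert-butyl 4-[(4S)-4-benzyl-2-oxooxazolidin-3-yl]-4-oxobutanoate | CC(C)(C)OC(=O)CCC(=O)N1[C@@H](Cc2ccccc2)COC1=O
F6 | step 4 | tert-butyl (3S)-3-{[(4S)-4-benzyl-2-oxooxazolidin-3-yl]carbonyl}-4-[4-(benzyloxy)-3-methoxy-5-(methoxymethoxy)phenyl]butanoate | CC(C)(C)OC(=O)C[C@H](Cc1cc(OCOC)c(OCc2ccccc2)c(OC)c1)C(=O)N1[C@@H](Cc2ccccc2)COC1=O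
F7 | step 4 | tert-butyl (3S)-4-[4-(benzyloxy)-3-methoxy-5-(methoxymethoxy)phenyl]-3-(hydroxymethyl)butanoate | CC(C)(C)OC(=O)C[C@H](Cc1cc(OCOC)c(OCc2ccccc2)c(OC)c1)CO
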